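The pyranone ring is closed last, at C2–C3. C3 is flanked by the C4 carbonyl and an aryl ring, the substitution of a donor/acceptor carbene. C2 is the benzylic carbon of ring B bound to O1, which in an open precursor is a hydridic ArO–CH2–Ar group lying 1,6 to C3. A chiral dirhodium catalyst inserts the C3 carbene of an α-aryl-α-diazoketone into one enantiotopic benzylic C–H, forming C2–C3 and the C2 stereocentre in one operation; C3 then equilibrates to trans. The precursor is an open diaryl diazoketone carrying the complete chalcone, with ring B held on a ring A oxygen as a 4-(benzyloxy)benzyl ether.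

Key step: step 6

Assumption: one enantiomer of Rh2(PTAD)4 is taken to favour the 2S series in this 1,6-insertion; which one is to be established on the first run. Chromanone numbering (O1, C2, C3, C4; fused ring A; 2-aryl ring B) is used throughout.

Step 1
Reactants: 1 1-[2,4-bis(benzyloxy)-6-hydroxyphenyl]ethan-1-one (2',4'-bis(benzyloxy)-6'-hydroxyacetophenone); 2 4-(benzyloxy)benzyl chloride (1.2 equiv)
Product: 3 1-{2,4-bis(benzyloxy)-6-[(4-(benzyloxy)benzyl)oxy]phenyl}ethan-1-one
Conditions: K2CO3, Bu4NI (cat.), DMF, 70 °C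
Reagents that add atoms: none
Why: Williamson etherification of the one free, hydrogen-bonded ortho phenol with a reactive benzylic chloride under iodide catalysis, heat overcoming the chelation to the acetyl group; it places ring B and its future C2 carbon on the oxygen that becomes O1, as the most electron-rich benzylic CH2 of the molecule.

Step 2
Reactants: 3 1-{2,4-bis(benzyloxy)-6-[(4-(benzyloxy)benzyl)oxy]phenyl}ethan-1-one
Product: 5 1-{2,4-bis(benzyloxy)-6-[(4-(benzyloxy)benzyl)oxy]phenyl}-2-diazoethan-1-one, via trifluoroacetyl ketone 4 (not isolated)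
Conditions: LiN(SiMe3)2, THF, −78 °C, then CF3CO2CH2CF3; aq. HCl work-up; then p-ABSA, Et3N, H2O (1 equiv), MeCN, rt
Reagents that add atoms: 4-acetamidobenzenesulfonyl azide (p-ABSA), CC(=O)Nc1ccc(cc1)S(=O)(=O)N=[N+]=[N-] (the two diazo nitrogens); 2,2,2-trifluoroethyl trifluoroacetate, O=C(OCC(F)(F)F)C(F)(F)F (the trifluoroacetyl group of 4 only, lost again)
Why: Detrifluoroacetylative diazo transfer, in which Claisen-type C-trifluoroacetylation of the lithium enolate of the methyl ketone gives the activated 1,3-diketone 4 and a Regitz diazo transfer then proceeds with loss of the trifluoroacetyl group onto the sulfonamide nitrogen, a sequence that serves simple methyl ketones where direct transfer does not.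

Step 3
Reactants: 6 4-hydroxy-3-iodobenzaldehyde
Product: 7 4-tert-butoxy-3-iodobenzaldehyde
Conditions: Me2NCH(O-t-Bu)2, toluene, 80 °C
Reagents that add atoms: N,N-dimethylformamide di-tert-butyl acetal, CN(C)C(OC(C)(C)C)OC(C)(C)C
Why: O-tert-butylation of an acidic phenol by an amide acetal (the phenol protonates the acetal and the phenoxide captures the tert-butyl group), chosen because a tert-butyl ether has no C–H on the carbon bound to oxygen, survives the base of step 4 and is cleaved by BCl3 in step 7.

Step 4
Reactants: 7 4-tert-butoxy-3-iodobenzaldehyde; 8 1-[2,4-bis(benzyloxy)phenyl]ethan-1-one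
Product: 9 (E)-1-[2,4-bis(benzyloxy)phenyl]-3-(4-tert-butoxy-3-iodophenyl)prop-2-en-1-one
Conditions: KOH, EtOH/THF, rt
Reagents that add atoms: none
Why: Claisen–Schmidt condensation of the methyl ketone enolate with the non-enolisable aldehyde followed by E1cB dehydration, which should give the conjugated enone as the thermodynamically preferred E isomer.

Step 5
Reactants: 5 1-{2,4-bis(benzyloxy)-6-[(4-(benzyloxy)benzyl)oxy]phenyl}-2-diazoethan-1-one (1.2 equiv); 9 (E)-1-[2,4-bis(benzyloxy)phenyl]-3-(4-tert-butoxy-3-iodophenyl)prop-2-en-1-one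
Product: 10 (E)-1-[2,4-bis(benzyloxy)phenyl]-3-{3-[2-(2,4-bis(benzyloxy)-6-{[4-(benzyloxy)benzyl]oxy}phenyl)-1-diazo-2-oxoethyl]-4-tert-butoxyphenyl}prop-2-en-1-one
Conditions: Pd(PPh3)4 (5 mol%), Ag2CO3 (0.5 equiv), Et3N, toluene, rt
Reagents that add atoms: none
Why: Palladium-catalysed C–H arylation of an acyldiazomethane by an aryl iodide with retention of the diazo group (oxidative addition to zerovalent palladium, base- and silver-assisted palladation of the diazo carbon, reductive elimination), which at room temperature should outrun loss of N2 while the enone and the ethers stay spectators.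

Step 6
Reactants: 10 the α-aryl-α-diazoketone of step 5
Product: 12 (2S,3R)-5,7-bis(benzyloxy)-2-[4-(benzyloxy)phenyl]-3-{5-[(E)-3-[2,4-bis(benzyloxy)phenyl]-3-oxoprop-1-en-1-yl]-2-tert-butoxyphenyl}chroman-4-one (2,3-trans), via cis-chromanone 11 (not isolated)
Conditions: Rh2(PTAD)4 [dirhodium tetrakis((1-adamantyl)(N-phthalimido)acetate)] (1 mol%, the enantiomer favouring the required 2S configuration), CH2Cl2, 0 °C to rt, slow addition of 10; then SiO2, CH2Cl2, rt
Reagents that add atoms: none
Why: Loss of N2 gives a donor/acceptor carbene bound to divalent rhodium at C3, which inserts through a concerted, hydride-transfer-like three-centre transition state into a benzylic C–H of the ortho ArO–CH2–Ar ether of ring A that carries ring B, forming C2–C3. The closest known reaction type is the C–H insertion of 2-alkoxyphenyl α-diazoketones to chroman-4-ones under chiral dirhodium tetracarboxylates, together with the enantioselective α-oxy benzylic insertions of aryl diazo compounds. The pyranone ring closes in the 1,6-insertion mode (six-membered cyclic transition state), the only mode open on the aroyl side because no C–H lies 1,5 to the carbene. C2 is controlled by the catalyst, which selects one of the two enantiotopic benzylic hydrogens; C3 is set kinetically in the insertion (cis isomer 11 expected in part) and is then brought to the trans (2S,3R) arrangement, both aryl groups equatorial, by enol-mediated equilibration on silica, a non-basic medium chosen so that no enolate can open the O1–C2 bond. The step needs the carbene to choose the 4-(benzyloxy)benzylic CH2 over the plain benzylic CH2 of the other ortho ether and over attack on the ether oxygens (oxonium ylide, [1,2]-benzyl shift); the substrate favours the first through the more hydridic p-alkoxy-substituted C–H, which better carries the positive charge that builds up at carbon in the transition state, and helps the second through the low basicity of aryl ether oxygens conjugated with the aroyl group. The tert-butyl ether on the C3-aryl ring offers no α-C–H for an otherwise favoured 1,5-insertion and leaves only unactivated methyl C–H bonds on that side.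

Step 7
Reactants: 12 the protected trans-chromanone of step 6
Product: 13 (2S,3R)-3-{5-[(E)-3-(2,4-dihydroxyphenyl)-3-oxoprop-1-en-1-yl]-2-hydroxyphenyl}-5,7-dihydroxy-2-(4-hydroxyphenyl)chroman-4-one (2,3-trans; CNP0272156.2)
Conditions: BCl3 (excess), pentamethylbenzene (excess), CH2Cl2, −78 to −30 °C; CHCl3/MeOH quench at −78 °C, aqueous work-up
Reagents that add atoms: none
Why: Lewis acid dealkylation with a non-basic cation scavenger, in which BCl3 cleaves the five benzyl ethers and the tert-butyl ether at low temperature while pentamethylbenzene traps the benzyl cations before they alkylate ring A, a non-reductive method that spares the enone; the acidic medium keeps C3 trans and avoids the base-induced opening of the O1–C2 bond that would racemise C2.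

Compound list
1 | 1-[2,4-bis(benzyloxy)-6-hydroxyphenyl]ethan-1-one | CC(=O)c1c(O)cc(OCc2ccccc2)cc1OCc1ccccc1 | starting material
2 | 4-(benzyloxy)benzyl chloride | ClCc1ccc(OCc2ccccc2)cc1 | starting material
3 | 1-{2,4-bis(benzyloxy)-6-[(4-(benzyloxy)benzyl)oxy]phenyl}ethan-1-one | CC(=O)c1c(OCc2ccc(OCc3ccccc3)cc2)cc(OCc2ccccc2)cc1OCc1ccccc1 | intermediate
4 | 1-{2,4-bis(benzyloxy)-6-[(4-(benzyloxy)benzyl)oxy]phenyl}-4,4,4-trifluorobutane-1,3-dione | O=C(CC(=O)C(F)(F)F)c1c(OCc2ccc(OCc3ccccc3)cc2)cc(OCc2ccccc2)cc1OCc1ccccc1 | intermediate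
5 | 1-{2,4-bis(benzyloxy)-6-[(4-(benzyloxy)benzyl)oxy]phenyl}-2-diazoethan-1-one | [N-]=[N+]=CC(=O)c1c(OCc2ccc(OCc3ccccc3)cc2)cc(OCc2ccccc2)cc1OCc1ccccc1 | intermediate
6 | 4-hydroxy-3-iodobenzaldehyde | O=Cc1ccc(O)c(I)c1 | starting material
7 | 4-tert-butoxy-3-iodobenzaldehyde | CC(C)(C)Oc1ccc(C=O)cc1I | intermediate
8 | 1-[2,4-bis(benzyloxy)phenyl]ethan-1-one | CC(=O)c1ccc(OCc2ccccc2)cc1OCc1ccccc1 | starting material
9 | (E)-1-[2,4-bis(benzyloxy)phenyl]-3-(4-tert-butoxy-3-iodophenyl)prop-2-en-1-one | O=C(/C=C/c1ccc(OC(C)(C)C)c(I)c1)c1ccc(OCc2ccccc2)cc1OCc1ccccc1 | intermediate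
10 | (E)-1-[2,4-bis(benzyloxy)phenyl]-3-{3-[2-(2,4-bis(benzyloxy)-6-{[4-(benzyloxy)benzyl]oxy}phenyl)-1-diazo-2-oxoethyl]-4-tert-butoxyphenyl}prop-2-en-1-one | [N-]=[N+]=C(C(=O)c1c(OCc2ccc(OCc3ccccc3)cc2)cc(OCc2ccccc2)cc1OCc1ccccc1)c1cc(/C=C/C(=O)c2ccc(OCc3ccccc3)cc2OCc2ccccc2)ccc1OC(C)(C)C | intermediate
11 | (2S,3S)-2,3-cis epimer of 12 | O=C(/C=C/c1ccc(OC(C)(C)C)c([C@@H]2C(=O)c3c(OCc4ccccc4)cc(OCc4ccccc4)cc3O[C@@H]2c2ccc(OCc3ccccc3)cc2)c1)c1ccc(OCc2ccccc2)cc1OCc1ccccc1 | intermediate
12 | (2S,3R)-5,7-bis(benzyloxy)-2-[4-(benzyloxy)phenyl]-3-{5-[(E)-3-[2,4-bis(benzyloxy)phenyl]-3-oxoprop-1-en-1-yl]-2-tert-butoxyphenyl}chroman-4-one | O=C(/C=C/c1ccc(OC(C)(C)C)c([C@H]2C(=O)c3c(OCc4ccccc4)cc(OCc4ccccc4)cc3O[C@@H]2c2ccc(OCc3ccccc3)cc2)c1)c1ccc(OCc2ccccc2)cc1OCc1ccccc1 | intermediate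
13 | (2S,3R)-3-{5-[(E)-3-(2,4-dihydroxyphenyl)-3-oxoprop-1-en-1-yl]-2-hydroxyphenyl}-5,7-dihydroxy-2-(4-hydroxyphenyl)chroman-4-one | O=C(/C=C/c1ccc(O)c([C@H]2C(=O)c3c(O)cc(O)cc3O[C@@H]2c2ccc(O)cc2)c1)c1ccc(O)cc1O | target

Total step count: 7. Longest linear sequence: 5 steps (steps 1, 2, 5, 6, 7 from compound 1; equally steps 3, 4, 5, 6, 7 from compound 6).

Steps most likely to fail (taken in route order; step 6 carries the greatest risk):

Step 5. The palladium-bound diazo species may lose N2 (carbene migratory insertion) before reductive elimination. The ortho tert-butoxy group may slow the coupling, and the diazoketone may add as a dipole to the enone. The fallback sets out from 3 and 9 and returns at 10. Ketone 3 is converted (Me3SiOTf, Et3N, CH2Cl2, 0 °C) into its silyl enol ether, {[1-(2,4-bis(benzyloxy)-6-{[4-(benzyloxy)benzyl]oxy}phenyl)vinyl]oxy}trimethylsilane F1. This is α-arylated with 9 under fluoride activation (Pd(dba)2, P(t-Bu)3, ZnF2, CsF, DMF, 70 °C), near-neutral conditions that should spare the enone, to give the deoxybenzoin (E)-1-[2,4-bis(benzyloxy)phenyl]-3-{3-[2-(2,4-bis(benzyloxy)-6-{[4-(benzyloxy)benzyl]oxy}phenyl)-2-oxoethyl]-4-tert-butoxyphenyl}prop-2-en-1-one F2. Regitz diazo transfer onto its doubly activated methylene (p-ABSA, DBU, MeCN, 0 °C) then gives 10.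

Step 6. The carbene may insert into the plain benzylic CH2 of the other ortho ether (poor site selectivity), which would give an isomeric 2-phenylchromanone. An ether oxygen of ring A may attack the carbene, giving an oxonium ylide and a [1,2]-benzyl shift to a benzofuranone. The catalyst may also discriminate the two enantiotopic benzylic hydrogens poorly. The fallback sets out from 3 and 9 through F1 and deoxybenzoin F2 of the preceding fallback and returns at 12; it keeps the same C2–C3 closure but reaches it by hydride abstraction. DDQ (1.1 equiv) with 2,6-dichloropyridine, LiClO4 and 4 Å sieves in 1,2-dichloroethane at rt should abstract hydride from the p-alkoxybenzylic ether, which this oxidant distinguishes from the plain benzyl ethers. The resulting aryloxy-stabilised benzylic cation is captured by the ketone enol (6-enolendo closure) to give the racemic trans-chromanone, that is 12 together with its mirror image, the (2R,3S)-enantiomer of 12 F3. The two are separated by preparative HPLC on a polysaccharide chiral stationary phase, and 12 is carried on.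

Step 7. BCl3 may ionise the p-oxybenzylic O1–C2 bond, and ring opening and reclosure would erode the configuration at C2. Further risks are Friedel–Crafts benzylation of ring A, incomplete loss of the tert-butyl group and cyclisation of the freed 2'-hydroxychalcone. The fallback sets out from 12 and returns at 13; it replaces the Lewis acid by a staged Brønsted acid unmasking. TFA in CH2Cl2 at 0 °C first removes only the tert-butyl ether, giving (2S,3R)-5,7-bis(benzyloxy)-2-[4-(benzyloxy)phenyl]-3-{5-[(E)-3-[2,4-bis(benzyloxy)phenyl]-3-oxoprop-1-en-1-yl]-2-hydroxyphenyl}chroman-4-one F4. Its five benzyl ethers are then cleaved by prolonged treatment with TFA and pentamethylbenzene at rt (push–pull acidolysis with the arene as benzyl acceptor), giving 13.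

Further compounds
F1 | step 5 | {[1-(2,4-bis(benzyloxy)-6-{[4-(benzyloxy)benzyl]oxy}phenyl)vinyl]oxy}trimethylsilane | C=C(O[Si](C)(C)C)c1c(OCc2ccc(OCc3ccccc3)cc2)cc(OCc2ccccc2)cc1OCc1ccccc1
F2 | step 5 | (E)-1-[2,4-bis(benzyloxy)phenyl]-3-{3-[2-(2,4-bis(benzyloxy)-6-{[4-(benzyloxy)benzyl]oxy}phenyl)-2-oxoethyl]-4-tert-butoxyphenyl}prop-2-en-1-one | O=C(Cc1cc(/C=C/C(=O)c2ccc(OCc3ccccc3)cc2OCc2ccccc2)ccc1OC(C)(C)C)c1c(OCc2ccc(OCc3ccccc3)cc2)cc(OCc2ccccc2)cc1OCc1ccccc1
F3 | step 6 | (2R,3S)-enantiomer of 12 | O=C(/C=C/c1ccc(OC(C)(C)C)c([C@@H]2C(=O)c3c(OCc4ccccc4)cc(OCc4ccccc4)cc3O[C@H]2c2ccc(OCc3ccccc3)cc2)c1)c1ccc(OCc2ccccc2)cc1OCc1ccccc1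
F4 | step 7 | (2S,3R)-5,7-bis(benzyloxy)-2-[4-(benzyloxy)phenyl]-3-{5-[(E)-3-[2,4-bis(benzyloxy)phenyl]-3-oxoprop-1-en-1-yl]-2-hydroxyphenyl}chroman-4-one | O=C(/C=C/c1ccc(O)c([C@H]2C(=O)c3c(OCc4ccccc4)cc(OCc4ccccc4)cc3O[C@@H]2c2ccc(OCc3ccccc3)cc2)c1)c1ccc(OCc2ccccc2)cc1OCc1ccccc1
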